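**Plan**
1. Retrosynthesis: the three MOM ethers go first; ring C is then cut at O1–C8a and C4–C4a, giving a ring-A aryne and a chain O1–C2–C3–C4(=O) that carries the chroman. The chain is cut at its acyl carbon (Claisen) to a chroman ester, the chroman at O1–C2 to a phenol with a C10 triene chain, and that at aryl–CH2 to a bromocatechol ester and β-ocimene.
2. Enabling feature: in ring A only the neighbours C4a (bonded to acyl carbon C4) and C8a (bonded to ether oxygen O1) carry ring-C atoms. C4a is flanked by C5–O, C8a by C8–H, and O1 and C4 are 1,3-related through C2–C3. A 3-alkoxyaryne C4a≡C8a can therefore take up a β-alkoxide oxygen at C8a (remote from C5–O) and the tethered acyl carbon at C4a, which also fixes 6-prenyl against 8-prenyl.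
3. Forward, ring A (steps 1–6): resorcinol, bis-MOM ether, C2 prenylation, meta C–H borylation/oxidation, carbamate-directed ortho-silylation, o-silylaryl triflate 14.
4. Forward, chroman part (steps 7–12): mono-MOM bromocatechol ester plus ocimene by B-alkyl Suzuki coupling; an enantioselective Wacker-type cyclisation forms the chroman ring, the quaternary C2 and the (E)-diene together; then Claisen condensation, asymmetric transfer hydrogenation and O-silylation to 25.
5. Ring order: chroman ring (step 9), ring C by aryne annulation (step 13), global deprotection (step 14).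
6. Stereochemistry: chroman C2 (S) from ligand-controlled oxypalladation; flavanone C2 (S) from catalyst-controlled transfer hydrogenation, carried through the annulation with its C–O bond intact.

Key step: step 13

Remark: methyl 3-bromo-4,5-dihydroxybenzoate and β-ocimene (E/Z mixture) are taken as catalogue materials; the antipodes of the BOXAX ligand and of the ruthenium catalyst are those that give the (S) centres drawn, assigned by analogy and to be confirmed on the first chiral intermediate.

Step 1
Reactants: 1 resorcinol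
Product: 2 1,3-bis(methoxymethoxy)benzene
Conditions: MOMCl (2.5 equiv), i-Pr2NEt (3 equiv), CH2Cl2, 0 °C → rt
Reagents that add atoms: chloromethyl methyl ether, COCCl
Why: Williamson-type double O-alkylation of the phenols by the reactive α-chloro ether gives acetal groups that later direct metalation and survive organolithium, fluoride and palladium chemistry; no stereocentre is formed.

Step 2
Reactants: 2 1,3-bis(methoxymethoxy)benzene; 3 prenyl bromide
Product: 5 1,3-bis(methoxymethoxy)-2-(3-methylbut-2-en-1-yl)benzene, via aryllithium 4 (not isolated)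
Conditions: n-BuLi (1.1 equiv), THF, 0 °C; then CuBr·SMe2 (0.1 equiv), 3, −78 °C → rt
Reagents that add atoms: none
Why: Directed ortho-metalation occurs at C2, the only position flanked by two coordinating MOM ethers, and copper-assisted SN2 allylation of the aryllithium installs the linear prenyl group.

Step 3
Reactants: 5 1,3-bis(methoxymethoxy)-2-(3-methylbut-2-en-1-yl)benzene
Product: 7 3,5-bis(methoxymethoxy)-4-(3-methylbut-2-en-1-yl)phenol, via arylboronate 6 (not isolated)
Conditions: [Ir(OMe)(cod)]2 (1.5 mol %), 4,4'-di-tert-butyl-2,2'-bipyridine (3 mol %), B2pin2 (1.0 equiv), THF, 70 °C; then aq. H2O2, aq. NaOH, 0 °C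
Reagents that add atoms: hydrogen peroxide, OO
Why: Sterically governed iridium-catalysed aromatic C–H borylation should take place at the only ring C–H not ortho to a substituent (para to the prenyl group), and basic peroxide converts the C–B bond into C–OH (one-pot borylation/oxidation) while the trisubstituted alkene is expected to stay inert.

Step 4
Reactants: 7 3,5-bis(methoxymethoxy)-4-(3-methylbut-2-en-1-yl)phenol
Product: 8 3,5-bis(methoxymethoxy)-4-(3-methylbut-2-en-1-yl)phenyl N-isopropylcarbamate
Conditions: i-PrNCO (1.5 equiv), Et3N (0.2 equiv), CH2Cl2, rt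
Reagents that add atoms: isopropyl isocyanate, CC(C)N=C=O
Why: Base-catalysed addition of the phenol to the isocyanate gives an O-aryl carbamate, a strong ortho-directing group that can later be removed under mild amine conditions.

Step 5
Reactants: 8 3,5-bis(methoxymethoxy)-4-(3-methylbut-2-en-1-yl)phenyl N-isopropylcarbamate
Product: 12 3,5-bis(methoxymethoxy)-4-(3-methylbut-2-en-1-yl)-2-(trimethylsilyl)phenyl N-isopropylcarbamate, via N-silyl carbamate 9 (not isolated), via aryllithium 10 (not isolated), via N-silyl arylsilane 11 (not isolated)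
Conditions: TBSOTf (1.1 equiv), TMEDA (1.1 equiv), Et2O, 0 °C → rt; then TMEDA (2 equiv), n-BuLi (2 equiv), −78 °C; then Me3SiCl (3 equiv), −78 °C → rt; cold aq. NaHSO4 (brief)
Reagents that add atoms: chlorotrimethylsilane, C[Si](C)(C)Cl
Why: After transient N-silylation the carbamate and the neighbouring MOM ether together direct ortho-lithiation to one of the two equivalent remaining ring positions (directed ortho-metalation), the aryllithium is silylated, and aqueous work-up removes the N-silyl group.

Step 6
Reactants: 12 3,5-bis(methoxymethoxy)-4-(3-methylbut-2-en-1-yl)-2-(trimethylsilyl)phenyl N-isopropylcarbamate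
Product: 14 3,5-bis(methoxymethoxy)-4-(3-methylbut-2-en-1-yl)-2-(trimethylsilyl)phenyl trifluoromethanesulfonate, via silylphenol 13 (not isolated)
Conditions: Et2NH (1.5 equiv), DBU (1.5 equiv), MeCN, 40 °C; then PhNTf2 (1.5 equiv), rt
Reagents that add atoms: N-phenylbis(trifluoromethanesulfonimide), O=S(=O)(N(c1ccccc1)S(=O)(=O)C(F)(F)F)C(F)(F)F
Why: Base-induced E1cB loss of isopropyl isocyanate (trapped by Et2NH as a urea) frees the o-silylphenoxide, which is triflated in the same flask to give the o-silylaryl triflate aryne precursor.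

Step 7
Reactants: 15 methyl 3-bromo-4,5-dihydroxybenzoate
Product: 16 methyl 3-bromo-4-hydroxy-5-(methoxymethoxy)benzoate
Conditions: NaH (2.2 equiv), DMF, 0 °C; then MOMCl (1.0 equiv), −20 °C → rt; aq. NH4Cl
Reagents that add atoms: chloromethyl methyl ether, COCCl
Why: In the catecholate dianion the oxide meta to the ester is the more basic and nucleophilic one, whereas the oxide para to the ester is delocalised into it and flanked by bromine, so one equivalent of MOMCl should alkylate O5 selectively (dianion-controlled regioselective Williamson etherification).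

Step 8
Reactants: 16 methyl 3-bromo-4-hydroxy-5-(methoxymethoxy)benzoate; 17 β-ocimene
Product: 19 methyl 3-[(3E)-3,7-dimethylocta-3,6-dien-1-yl]-4-hydroxy-5-(methoxymethoxy)benzoate (E/Z mixture at the 3,4-alkene), via alkylborane 18 (not isolated)
Conditions: 17 (1.5 equiv), 9-BBN-H (1.5 equiv), THF, 0 °C → rt; then 16, PdCl2(dppf) (5 mol %), aq. K3PO4 (4 equiv), DMF, 60 °C
Reagents that add atoms: none
Why: 9-BBN should hydroborate only the monosubstituted terminal alkene of ocimene (anti-Markovnikov) and leave both trisubstituted alkenes, and B-alkyl Suzuki–Miyaura coupling then joins the primary alkylborane to the aryl bromide; no stereocentre is formed.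

Step 9
Reactants: 19 methyl 3-[(3E)-3,7-dimethylocta-3,6-dien-1-yl]-4-hydroxy-5-(methoxymethoxy)benzoate
Product: 20 methyl (2S)-8-(methoxymethoxy)-2-methyl-2-[(1E)-4-methylpenta-1,3-dien-1-yl]-3,4-dihydro-2H-chromene-6-carboxylate
Conditions: Pd(OCOCF3)2 (10 mol %), 2,2'-bis(4-benzyl-4,5-dihydro-1,3-oxazol-2-yl)-1,1'-binaphthyl (Bn-BOXAX, 20 mol %), p-benzoquinone (4 equiv), MeOH, 60 °C
Reagents that add atoms: none
Why: In this enantioselective Wacker-type oxidative cyclisation the phenol adds to the alkene bound to the chiral bis(oxazoline) complex of divalent palladium in a 6-exo oxypalladation that creates the quaternary C2 (the ligand fixes the alkene face and hence the (S) configuration), β-hydride elimination towards the allylic CH2 releases the conjugated (E)-diene, and benzoquinone reoxidises zerovalent palladium.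

Step 10
Reactants: 20 methyl (2S)-8-(methoxymethoxy)-2-methyl-2-[(1E)-4-methylpenta-1,3-dien-1-yl]-3,4-dihydro-2H-chromene-6-carboxylate; 21 N-methoxy-N-methylacetamide
Product: 23 3-[(2S)-8-(methoxymethoxy)-2-methyl-2-[(1E)-4-methylpenta-1,3-dien-1-yl]chroman-6-yl]-N-methoxy-N-methyl-3-oxopropanamide, via lithium enolate 22 (not isolated)
Conditions: 21 (3 equiv), LiN(i-Pr)2 (3 equiv), THF, −78 °C; then 20, −78 → −20 °C; aq. NH4Cl
Reagents that add atoms: none
Why: In this crossed Claisen condensation the amide enolate is acylated on carbon by the aryl ester, and the product is held as its enolate by the excess base so that only one acyl transfer occurs.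

Step 11
Reactants: 23 the β-keto Weinreb amide
Product: 24 (3S)-3-hydroxy-3-[(2S)-8-(methoxymethoxy)-2-methyl-2-[(1E)-4-methylpenta-1,3-dien-1-yl]chroman-6-yl]-N-methoxy-N-methylpropanamide
Conditions: RuCl[(S,S)-TsDPEN](p-cymene) (2 mol %), HCO2H/Et3N (1:1), EtOAc, 30 °C
Reagents that add atoms: none
Why: Noyori–Ikariya asymmetric transfer hydrogenation reduces the aryl ketone through the six-membered outer-sphere transition state in which the CH–π contact between the arene ligand and ring B selects the carbonyl face, so the (S,S)-catalyst should give the (S)-carbinol while C=C bonds stay untouched.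

Step 12
Reactants: 24 the (3S)-β-hydroxy Weinreb amide
Product: 25 (3S)-3-[(2S)-8-(methoxymethoxy)-2-methyl-2-[(1E)-4-methylpenta-1,3-dien-1-yl]chroman-6-yl]-N-methoxy-N-methyl-3-(trimethylsilyloxy)propanamide
Conditions: Me3SiCl (1.5 equiv), imidazole (2.5 equiv), CH2Cl2, 0 °C
Reagents that add atoms: chlorotrimethylsilane, C[Si](C)(C)Cl
Why: Silylation of the secondary alcohol replaces the O–H proton by a fluoride-labile group, so that step 13 can release the alkoxide without any proton source; the stereocentre is untouched.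

Step 13
Reactants: 25 the β-silyloxy Weinreb amide; 14 the o-silylaryl triflate
Product: 30 (2S)-5,7-bis(methoxymethoxy)-2-[(2S)-8-(methoxymethoxy)-2-methyl-2-[(1E)-4-methylpenta-1,3-dien-1-yl]chroman-6-yl]-6-(3-methylbut-2-en-1-yl)chroman-4-one, via caesium alkoxide 26 (not isolated), via aryne 27 (not isolated), via arylcaesium 28 (not isolated), via tetrahedral adduct 29 (not isolated)
Conditions: 14 (1.5 equiv), CsF (4 equiv), 18-crown-6 (1 equiv), THF, 0 → 25 °C; then aq. NH4Cl, 0 °C
Reagents that add atoms: none
Why: Proposed new method: fluoride cleaves the O–SiMe3 bond of 25 to the proton-free alkoxide 26 and the C–SiMe3 bond of 14 (with 1,2-loss of triflate) to aryne 27; 26 adds to the aryne carbon remote from the C5 MOM ether (future C8a) because the inductively withdrawing alkoxy group distorts the triple bond so that the carbanion develops at C4a, next to that oxygen, and arylcaesium 28 then attacks the Weinreb amide carbonyl to give the N,O-chelated tetrahedral adduct 29, which releases ketone 30 only on aqueous quench. The closest known reactions are the aryne annulation of salicylate esters to xanthones and the insertion of arynes into the N–C(O) bond of β-lactams to give 2,3-dihydroquinolin-4-ones; here the O-nucleophile is an aliphatic β-alkoxide. Ring C is closed as a stepwise formal [4+2] annulation, intermolecular C–O bond formation followed by a 6-exo-trig acyl addition. No stereocentre is created: C2 keeps the (S) configuration from step 11 because its C–O bond is never broken and because the ketone, which could open by β-elimination, stays masked as 29 until work-up. The selectivities needed are regioselectivity (O1 at C8a, not C4a, which also decides 6-prenyl against 8-prenyl), secured by the single alkoxy group beside the triple bond, and acyl capture over protonation of 28, secured by the silyl ether pronucleophile, the aprotic medium and the six-membered geometry.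

Step 14
Reactants: 30 the tris-MOM flavanone
Product: 31 (2S)-5,7-dihydroxy-2-[(2S)-8-hydroxy-2-methyl-2-[(1E)-4-methylpenta-1,3-dien-1-yl]-3,4-dihydro-2H-chromen-6-yl]-6-(3-methylbut-2-en-1-yl)-2,3-dihydro-4H-chromen-4-one
Conditions: ZnBr2 (3 equiv), n-PrSH (6 equiv), CH2Cl2, 0 °C, short reaction time
Reagents that add atoms: none
Why: ZnBr2 activates the acetal oxygens and the soft thiol captures the methoxymethyl cation (Lewis acid/thiol acetal cleavage), a fast non-protic deprotection that should leave the tertiary dienylic aryl ether, the prenyl group and the base-sensitive C2 stereocentre intact.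

**Compound list**
1 | resorcinol | Oc1cccc(O)c1 | starting material
2 | 1,3-bis(methoxymethoxy)benzene | COCOc1cccc(OCOC)c1 | intermediate
3 | prenyl bromide (1-bromo-3-methylbut-2-ene) | CC(C)=CCBr | starting material
4 | [2,6-bis(methoxymethoxy)phenyl]lithium | COCOc1cccc(OCOC)c1[Li] | intermediate (not isolated)
5 | 1,3-bis(methoxymethoxy)-2-(3-methylbut-2-en-1-yl)benzene | COCOc1cccc(OCOC)c1CC=C(C)C | intermediate
6 | 2-[3,5-bis(methoxymethoxy)-4-(3-methylbut-2-en-1-yl)phenyl]-4,4,5,5-tetramethyl-1,3,2-dioxaborolane | COCOc1cc(B2OC(C)(C)C(C)(C)O2)cc(OCOC)c1CC=C(C)C | intermediate (not isolated)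
7 | 3,5-bis(methoxymethoxy)-4-(3-methylbut-2-en-1-yl)phenol | COCOc1cc(O)cc(OCOC)c1CC=C(C)C | intermediate
8 | 3,5-bis(methoxymethoxy)-4-(3-methylbut-2-en-1-yl)phenyl N-isopropylcarbamate | COCOc1cc(OC(=O)NC(C)C)cc(OCOC)c1CC=C(C)C | intermediate
9 | N-(tert-butyldimethylsilyl) derivative of carbamate 8 | COCOc1cc(OC(=O)N(C(C)C)[Si](C)(C)C(C)(C)C)cc(OCOC)c1CC=C(C)C | intermediate (not isolated)
10 | 2-lithio derivative of 9 (lithium between the carbamate oxygen and a MOM ether) | [Li]c1c(OCOC)c(CC=C(C)C)c(OCOC)cc1OC(=O)N(C(C)C)[Si](C)(C)C(C)(C)C | intermediate (not isolated)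
11 | 2-(trimethylsilyl) derivative of 9 | C[Si](C)(C)c1c(OCOC)c(CC=C(C)C)c(OCOC)cc1OC(=O)N(C(C)C)[Si](C)(C)C(C)(C)C | intermediate (not isolated)
12 | 3,5-bis(methoxymethoxy)-4-(3-methylbut-2-en-1-yl)-2-(trimethylsilyl)phenyl N-isopropylcarbamate | C[Si](C)(C)c1c(OCOC)c(CC=C(C)C)c(OCOC)cc1OC(=O)NC(C)C | intermediate
13 | 3,5-bis(methoxymethoxy)-4-(3-methylbut-2-en-1-yl)-2-(trimethylsilyl)phenol | C[Si](C)(C)c1c(OCOC)c(CC=C(C)C)c(OCOC)cc1O | intermediate (not isolated)
14 | 3,5-bis(methoxymethoxy)-4-(3-methylbut-2-en-1-yl)-2-(trimethylsilyl)phenyl trifluoromethanesulfonate | C[Si](C)(C)c1c(OCOC)c(CC=C(C)C)c(OCOC)cc1OS(=O)(=O)C(F)(F)F | intermediate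
15 | methyl 3-bromo-4,5-dihydroxybenzoate | COC(=O)c1cc(O)c(O)c(Br)c1 | starting material
16 | methyl 3-bromo-4-hydroxy-5-(methoxymethoxy)benzoate | COC(=O)c1cc(OCOC)c(O)c(Br)c1 | intermediate
17 | β-ocimene, 3,7-dimethylocta-1,3,6-triene (commercial E/Z mixture, E isomer drawn) | C=C/C(C)=C/CC=C(C)C | starting material
18 | 9-[(3E)-3,7-dimethylocta-3,6-dien-1-yl]-9-borabicyclo[3.3.1]nonane | B1(C2CCCC1CCC2)CC/C(C)=C/CC=C(C)C | intermediate (not isolated)
19 | methyl 3-[(3E)-3,7-dimethylocta-3,6-dien-1-yl]-4-hydroxy-5-(methoxymethoxy)benzoate (E/Z mixture, E drawn) | COC(=O)c1cc(OCOC)c(O)c(CC/C(C)=C/CC=C(C)C)c1 | intermediate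
20 | methyl (2S)-8-(methoxymethoxy)-2-methyl-2-[(1E)-4-methylpenta-1,3-dien-1-yl]-3,4-dihydro-2H-chromene-6-carboxylate | CC(C)=C/C=C/[C@]1(C)CCc2cc(C(=O)OC)cc(OCOC)c2O1 | intermediate
21 | N-methoxy-N-methylacetamide | CC(=O)N(C)OC | starting material
22 | lithium enolate of N-methoxy-N-methylacetamide | C=C(O[Li])N(C)OC | intermediate (not isolated)
23 | 3-[(2S)-8-(methoxymethoxy)-2-methyl-2-[(1E)-4-methylpenta-1,3-dien-1-yl]chroman-6-yl]-N-methoxy-N-methyl-3-oxopropanamide | CC(C)=C/C=C/[C@]1(C)CCc2cc(C(=O)CC(=O)N(C)OC)cc(OCOC)c2O1 | intermediate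
24 | (3S)-3-hydroxy-3-[(2S)-8-(methoxymethoxy)-2-methyl-2-[(1E)-4-methylpenta-1,3-dien-1-yl]chroman-6-yl]-N-methoxy-N-methylpropanamide | CC(C)=C/C=C/[C@]1(C)CCc2cc([C@@H](O)CC(=O)N(C)OC)cc(OCOC)c2O1 | intermediate
25 | O-trimethylsilyl ether of 24 | CC(C)=C/C=C/[C@]1(C)CCc2cc([C@@H](O[Si](C)(C)C)CC(=O)N(C)OC)cc(OCOC)c2O1 | intermediate
26 | caesium alkoxide of 24 | CC(C)=C/C=C/[C@]1(C)CCc2cc([C@@H]([O-])CC(=O)N(C)OC)cc(OCOC)c2O1.[Cs+] | intermediate (not isolated)
27 | 3,5-bis(methoxymethoxy)-4-(3-methylbut-2-en-1-yl)benzyne (1,2-didehydrobenzene) | C1#CC=C(OCOC)C(CC=C(C)C)=C1OCOC | intermediate (not isolated)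
28 | arylcaesium from addition of 26 to 27 (aryl ether of 24, caesium on the ring carbon between the ether oxygen and a MOM ether) | CC(C)=C/C=C/[C@]1(C)CCc2cc([C@@H](Oc3cc(OCOC)c(CC=C(C)C)c(OCOC)c3[Cs])CC(=O)N(C)OC)cc(OCOC)c2O1 | intermediate (not isolated)
29 | caesium salt of the cyclic N,O-hemiaminal at C4 of the chromanone ring (epimers at C4) | CC(C)=C/C=C/[C@]1(C)CCc2cc([C@@H]3CC([O-])(N(C)OC)c4c(cc(OCOC)c(CC=C(C)C)c4OCOC)O3)cc(OCOC)c2O1.[Cs+] | intermediate (not isolated)
30 | (2S)-5,7-bis(methoxymethoxy)-2-[(2S)-8-(methoxymethoxy)-2-methyl-2-[(1E)-4-methylpenta-1,3-dien-1-yl]chroman-6-yl]-6-(3-methylbut-2-en-1-yl)chroman-4-one | CC(C)=C/C=C/[C@]1(C)CCc2cc([C@@H]3CC(=O)c4c(cc(OCOC)c(CC=C(C)C)c4OCOC)O3)cc(OCOC)c2O1 | intermediate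
31 | (2S)-5,7-dihydroxy-2-[(2S)-8-hydroxy-2-methyl-2-[(1E)-4-methylpenta-1,3-dien-1-yl]-3,4-dihydro-2H-chromen-6-yl]-6-(3-methylbut-2-en-1-yl)-2,3-dihydro-4H-chromen-4-one | CC(C)=C/C=C/[C@]1(C)CCc2cc([C@@H]3CC(=O)c4c(cc(O)c(CC=C(C)C)c4O)O3)cc(O)c2O1 | target

**Step count and risks**
Total steps: 14. Longest linear sequence: 8 steps (steps 7–14, or steps 1–6 followed by 13 and 14).

Most likely to fail:

Step 13 (proposed new method). The arylcaesium may be protonated, or may remove an α-proton of the amide and expel the aryloxide, before it reaches the carbonyl. The free alkoxide may also fragment by retro-aldol and recombine, eroding the C2 configuration, or lose the race for the aryne to fluoride. The fallback uses known reactions and sets out from 23 and 8. Transfer hydrogenation of 23 with the (R,R)-configured ruthenium catalyst gives the (3R)-hydroxy Weinreb amide F1. Carbamate 8 is N-silylated and ortho-lithiated as in step 5 (9, 10), and aryllithium 10 is added at −78 °C to F1 previously deprotonated with i-PrMgCl (Weinreb ketone synthesis). This gives the N-silyl keto carbamate F2 and, after aqueous work-up, the keto carbamate F3. Et2NH/DBU in MeCN then frees the 2'-hydroxy β-hydroxy ketone F4. Mitsunobu cyclisation (PPh3, diisopropyl azodicarboxylate, THF, 0 °C) closes ring C by SN2 attack of the phenol on the benzylic carbinol with inversion, and the route is rejoined at 30.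

Step 9. Face control by the ligand may be incomplete on the skipped diene, and the palladium hydride or divalent palladium may isomerise or further oxidise the newly formed conjugated diene. The fallback builds the diene after ring closure and sets out from 16. B-alkyl Suzuki coupling of 16 with the 9-BBN adduct of commercial 3-methylpenta-1,3-diene, 9-(3-methylpent-3-en-1-yl)-9-borabicyclo[3.3.1]nonane F5, gives the pentenylphenol F6. The same Pd(OCOCF3)2/BOXAX/benzoquinone cyclisation, now on the exact precedented substrate type, gives the (2S)-2-vinylchroman F7. Lemieux–Johnson cleavage (OsO4 cat., NaIO4, 2,6-lutidine, dioxane/water) gives the chroman-2-carbaldehyde F8. Horner–Wadsworth–Emmons olefination with diethyl (3-methylbut-2-en-1-yl)phosphonate (LiN(SiMe3)2, THF, −78 °C → rt) installs the (E)-diene and returns to 20.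

Step 14. The Lewis acid may ionise the tertiary dienylic aryl ether, the prenyl group may cyclise onto a freed neighbouring phenol, or ring C may open and reclose with loss of configuration. The fallback exchanges the protecting groups instead of cleaving them with acid and sets out from 30. Me3SiOTf/2,2'-bipyridyl (CH2Cl2, 0 °C) transfers the three methoxymethyl groups to the bipyridyl nitrogen and leaves the tris(trimethylsilyl) ether F9. Methanolysis of F9 at rt under neutral conditions gives 31.

**Further compounds**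
F1 | step 13 | (3R)-3-hydroxy-3-[(2S)-8-(methoxymethoxy)-2-methyl-2-[(1E)-4-methylpenta-1,3-dien-1-yl]chroman-6-yl]-N-methoxy-N-methylpropanamide | CC(C)=C/C=C/[C@]1(C)CCc2cc([C@H](O)CC(=O)N(C)OC)cc(OCOC)c2O1
F2 | step 13 | (3R)-β-hydroxy ketone with ring A as its N-(tert-butyldimethylsilyl)-N-isopropylcarbamate | CC(C)=C/C=C/[C@]1(C)CCc2cc([C@H](O)CC(=O)c3c(OCOC)c(CC=C(C)C)c(OCOC)cc3OC(=O)N(C(C)C)[Si](C)(C)C(C)(C)C)cc(OCOC)c2O1
F3 | step 13 | (3R)-β-hydroxy ketone with ring A as its N-isopropylcarbamate | CC(C)=C/C=C/[C@]1(C)CCc2cc([C@H](O)CC(=O)c3c(OCOC)c(CC=C(C)C)c(OCOC)cc3OC(=O)NC(C)C)cc(OCOC)c2O1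
F4 | step 13 | (3R)-3-hydroxy-1-[2-hydroxy-4,6-bis(methoxymethoxy)-5-(3-methylbut-2-en-1-yl)phenyl]-3-[(2S)-8-(methoxymethoxy)-2-methyl-2-[(1E)-4-methylpenta-1,3-dien-1-yl]chroman-6-yl]propan-1-one | CC(C)=C/C=C/[C@]1(C)CCc2cc([C@H](O)CC(=O)c3c(OCOC)c(CC=C(C)C)c(OCOC)cc3O)cc(OCOC)c2O1
F5 | step 9 | 9-[(3E)-3-methylpent-3-en-1-yl]-9-borabicyclo[3.3.1]nonane (E/Z mixture, E drawn) | B1(C2CCCC1CCC2)CC/C(C)=C/C
F6 | step 9 | methyl 4-hydroxy-3-(methoxymethoxy)-5-[(3E)-3-methylpent-3-en-1-yl]benzoate (E/Z mixture, E drawn) | COC(=O)c1cc(OCOC)c(O)c(CC/C(C)=C/C)c1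
F7 | step 9 | methyl (2S)-2-ethenyl-8-(methoxymethoxy)-2-methyl-3,4-dihydro-2H-chromene-6-carboxylate | C=C[C@]1(C)CCc2cc(C(=O)OC)cc(OCOC)c2O1
F8 | step 9 | methyl (2S)-2-formyl-8-(methoxymethoxy)-2-methyl-3,4-dihydro-2H-chromene-6-carboxylate | O=C[C@]1(C)CCc2cc(C(=O)OC)cc(OCOC)c2O1
F9 | step 14 | tris(trimethylsilyl) ether of 31 (silyl groups on O5, O7 and the chroman O8) | CC(C)=C/C=C/[C@]1(C)CCc2cc([C@@H]3CC(=O)c4c(cc(O[Si](C)(C)C)c(CC=C(C)C)c4O[Si](C)(C)C)O3)cc(O[Si](C)(C)C)c2O1
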